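**Strategy.** The target is the meso, all-cis 2,5-diaryl-3,4-bis(hydroxymethyl)oxolane. Its ring is cut at O1–C5 and C2–C3. C5, C4 and C3 come from an aryl cyclopropane-1,1-diester, and O1 and C2 from O-benzylsyringaldehyde. One Lewis acid-catalysed (3+2) annulation closes the oxolane, makes both bonds and sets C2 and C5. It exploits the bis-benzylic C2–O1–C5 ether of this ring and its cis aryl groups. Since the aldehyde oxygen enters at C5 with inversion, the 4,5-cis relationship requires the trans cyclopropane, made from an E alkene; the cis isomer would give a 4,5-trans ring. The C4 arm carries a silyl ether, whose release forms a cis-fused lactone that fixes C3.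

Key step: step 7

Assumption: the target is achiral (meso), so all chiral intermediates are made as racemates, and each SMILES shows one enantiomer only to define the relative configuration.
Oxolane numbering: O1, C2 (former aldehyde carbon), C3 (former malonate carbon), C4 (carbon bearing the arm from the alkene), C5 (former benzylic cyclopropane carbon).

**Step 1**
Reactants: 1 syringaldehyde
Product: 2 4-(benzyloxy)-3,5-dimethoxybenzaldehyde
Conditions: BnBr (1.1 equiv), K2CO3, DMF, 60 °C
Reagents that add atoms: benzyl bromide, BrCc1ccccc1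
Why: Williamson ether synthesis, in which the acidic phenoxide of 1 is alkylated by the reactive benzylic bromide while the aldehyde is inert to carbonate.

**Step 2**
Reactants: 2 4-(benzyloxy)-3,5-dimethoxybenzaldehyde; 3 triethyl phosphonoacetate
Product: 4 ethyl (E)-3-[4-(benzyloxy)-3,5-dimethoxyphenyl]prop-2-enoate
Conditions: NaH, THF, 0 °C → rt
Reagents that add atoms: none
Why: Horner–Wadsworth–Emmons olefination with a stabilised phosphonate anion is reversible in its addition step and should therefore give the E alkene, the geometry that the annulation needs once it has been carried into the cyclopropane.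

**Step 3**
Reactants: 4 ethyl (E)-3-[4-(benzyloxy)-3,5-dimethoxyphenyl]prop-2-enoate
Product: 5 (E)-3-[4-(benzyloxy)-3,5-dimethoxyphenyl]prop-2-en-1-ol
Conditions: i-Bu2AlH (2.5 equiv), CH2Cl2, −78 °C; aq. Rochelle salt
Reagents that add atoms: none
Why: 1,2-Reduction of a conjugated ester by an electrophilic aluminium hydride at low temperature stops at the allylic alcohol and leaves the alkene geometry and the benzyl ether untouched.

**Step 4**
Reactants: 5 (E)-3-[4-(benzyloxy)-3,5-dimethoxyphenyl]prop-2-en-1-ol
Product: 6 (E)-{3-[4-(benzyloxy)-3,5-dimethoxyphenyl]prop-2-enyloxy}(tert-butyl)diphenylsilane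
Conditions: TBDPSCl, imidazole, DMF, rt
Reagents that add atoms: tert-butyl(chloro)diphenylsilane, CC(C)(C)[Si](Cl)(c1ccccc1)c1ccccc1
Why: Imidazole-promoted silylation of a primary alcohol gives an ether whose hindered, weakly basic oxygen should not trap the rhodium carbene as an oxonium ylide, should tolerate the tin triflate, and can later be removed without touching the aryl benzyl ethers.

**Step 5**
Reactants: 7 dimethyl malonate
Product: 8 dimethyl diazomalonate
Conditions: 4-acetamidobenzenesulfonyl azide, Et3N, MeCN, 0 °C → rt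
Reagents that add atoms: 4-acetamidobenzenesulfonyl azide, CC(=O)Nc1ccc(cc1)S(=O)(=O)N=[N+]=[N-]
Why: Regitz diazo transfer from a sulfonyl azide to the amine-generated malonate enolate is the standard entry to diazomalonates.

**Step 6**
Reactants: 6 (E)-cinnamyl silyl ether; 8 dimethyl diazomalonate
Product: 9 dimethyl trans-2-[4-(benzyloxy)-3,5-dimethoxyphenyl]-3-[(tert-butyldiphenylsilyloxy)methyl]cyclopropane-1,1-dicarboxylate (aryl and silyloxymethyl on opposite faces; racemic)
Conditions: Rh2(esp)2 (1 mol%; esp = α,α,α′,α′-tetramethyl-1,3-benzenedipropanoate), CH2Cl2, reflux, 8 (2 equiv) by syringe pump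
Reagents that add atoms: none
Why: Rhodium carbene cyclopropanation is a concerted syn addition to the electron-rich styrenyl alkene, so the E geometry of 6 is copied stereospecifically into the trans relationship of the aryl and silyloxymethyl groups (two stereocentres, racemic), and the chelating esp ligand keeps the catalyst alive with the sluggish malonate carbene.

**Step 7**
Reactants: 9 trans cyclopropane diester; 2 4-(benzyloxy)-3,5-dimethoxybenzaldehyde
Product: 10 dimethyl 2,5-bis[4-(benzyloxy)-3,5-dimethoxyphenyl]-4-[(tert-butyldiphenylsilyloxy)methyl]oxolane-3,3-dicarboxylate (C2-aryl, C5-aryl and the C4 arm all cis; racemic)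
Conditions: Sn(OTf)2 (10 mol%), 2 (2 equiv), 4 Å MS, CH2Cl2, −20 °C → rt; filtration through silica as soon as 9 is consumed
Reagents that add atoms: none
Why: Two-point binding of the divalent tin triflate to the diester carbonyls weakens the C1–C2(aryl) bond of 9, the carbonyl oxygen of 2 displaces the malonate carbon from the benzylic carbon in an SN2-like attack on a tight ion pair (O1–C5), and after rotation about C4–C5 the tin malonate enolate adds to the oxocarbenium carbon (C2–C3). This is the known Lewis acid-catalysed (3+2) annulation of 2-arylcyclopropane-1,1-diesters with aldehydes, which also extends to 2,3-disubstituted cyclopropanes. The oxolane closes in a 5-(enolexo)-endo-trig mode, because the attacked C2=O1 oxocarbenium bond lies inside the new ring, a closure that is feasible for such a cationic acceptor. C5 is set by the substrate, since inversion at the benzylic carbon with C4 untouched turns the trans cyclopropane into the 4,5-cis pair, and C2 is set in the closure, where the E oxocarbenium ion folds into an envelope that places the two aryl groups pseudoequatorial and hence cis. The step needs cleavage of C1–C2 rather than C1–C3, which the aryl donor secures, and capture before free ionisation, which is favoured by the nucleophilic electron-rich aldehyde, by the 4-benzyloxy oxygen being twisted out of conjugation by its two ortho methoxy groups, and by the low temperature. The trans cyclopropane is also the more stable isomer, so reversible opening and reclosure should not erode its geometry.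

**Step 8**
Reactants: 10 oxolane-3,3-diester
Product: 12 cis-fused lactone ester methyl 6,8-bis[4-(benzyloxy)-3,5-dimethoxyphenyl]-2-oxo-3,7-dioxabicyclo[3.3.0]octane-1-carboxylate (both aryl groups on the oxolane face that carries the lactone ring; racemic), via hydroxy diester 11 (not isolated)
Conditions: n-Bu4NF (1.2 equiv), THF, 0 °C → rt
Reagents that add atoms: none
Why: Fluoride desilylation frees the C4 alkoxide, which undergoes 5-exo-trig transesterification only with the C3 ester on its own face because a trans-fused bicyclo[3.3.0] lactone is too strained, so C3 becomes a defined quaternary centre whose surviving carbonyl carbon is cis to C4.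

**Step 9**
Reactants: 12 lactone ester
Product: 13 6,8-bis[4-(benzyloxy)-3,5-dimethoxyphenyl]-3,7-dioxabicyclo[3.3.0]octan-2-one (cis-fused; all four oxolane substituents cis; racemic)
Conditions: LiCl (5 equiv), H2O (3 equiv), DMSO, 140 °C
Reagents that add atoms: none
Why: Krapcho demethoxycarbonylation (chloride attack on the methyl group, then loss of CO2) gives the lactone enolate, whose protonation can only restore the cis ring fusion, so that C3–H ends on the convex face and the C3 carbon arm stays cis to the C2 aryl group and to C4 under kinetic and thermodynamic control alike.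

**Step 10**
Reactants: 13 cis-fused lactone
Product: 14 all-cis-{2,5-bis[4-(benzyloxy)-3,5-dimethoxyphenyl]oxolane-3,4-diyl}dimethanol (meso)
Conditions: LiAlH4, THF, 0 °C → rt
Reagents that add atoms: none
Why: Lithium aluminium hydride reduction of a γ-lactone gives the 1,4-diol without touching any stereocentre, since hydride addition outruns enolisation and the benzyl ethers are inert.

**Step 11**
Reactants: 14 bis(benzyl ether) diol
Product: 15 (2R,3R,4S,5S)-[2,5-bis(4-hydroxy-3,5-dimethoxyphenyl)oxolane-3,4-diyl]dimethanol (meso, all-cis; target)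
Conditions: H2 (1 atm), 10% Pd/C, EtOAc–MeOH, rt
Reagents that add atoms: none
Why: Catalytic hydrogenolysis cleaves aryl benzyl ethers much faster than the secondary benzylic C–O bonds of the oxolane, so a neutral medium, one atmosphere of hydrogen and interruption after two equivalents should free both phenols and leave the four stereocentres alone.

**Compound list**
1 | syringaldehyde (4-hydroxy-3,5-dimethoxybenzaldehyde) | COc1cc(C=O)cc(OC)c1O | starting material
2 | 4-(benzyloxy)-3,5-dimethoxybenzaldehyde | COc1cc(C=O)cc(OC)c1OCc2ccccc2 | intermediate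
3 | triethyl phosphonoacetate | CCOC(=O)CP(=O)(OCC)OCC | starting material
4 | ethyl (E)-3-[4-(benzyloxy)-3,5-dimethoxyphenyl]prop-2-enoate | CCOC(=O)/C=C/c1cc(OC)c(OCc2ccccc2)c(OC)c1 | intermediate
5 | (E)-3-[4-(benzyloxy)-3,5-dimethoxyphenyl]prop-2-en-1-ol | OC/C=C/c1cc(OC)c(OCc2ccccc2)c(OC)c1 | intermediate
6 | (E)-{3-[4-(benzyloxy)-3,5-dimethoxyphenyl]prop-2-enyloxy}(tert-butyl)diphenylsilane | CC(C)(C)[Si](OC/C=C/c1cc(OC)c(OCc2ccccc2)c(OC)c1)(c3ccccc3)c4ccccc4 | intermediate
7 | dimethyl malonate | COC(=O)CC(=O)OC | starting material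
8 | dimethyl diazomalonate | COC(=O)C(=[N+]=[N-])C(=O)OC | intermediate
9 | dimethyl trans-2-[4-(benzyloxy)-3,5-dimethoxyphenyl]-3-[(tert-butyldiphenylsilyloxy)methyl]cyclopropane-1,1-dicarboxylate (racemic) | COC(=O)C1(C(=O)OC)[C@H](c2cc(OC)c(OCc3ccccc3)c(OC)c2)[C@H]1CO[Si](c4ccccc4)(c5ccccc5)C(C)(C)C | intermediate
10 | dimethyl 2,4,5-all-cis-2,5-bis[4-(benzyloxy)-3,5-dimethoxyphenyl]-4-[(tert-butyldiphenylsilyloxy)methyl]oxolane-3,3-dicarboxylate (racemic) | COc1cc([C@H]2O[C@@H](c3cc(OC)c(OCc4ccccc4)c(OC)c3)[C@@H](CO[Si](c5ccccc5)(c6ccccc6)C(C)(C)C)C2(C(=O)OC)C(=O)OC)cc(OC)c1OCc7ccccc7 | intermediate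
11 | dimethyl 2,4,5-all-cis-2,5-bis[4-(benzyloxy)-3,5-dimethoxyphenyl]-4-(hydroxymethyl)oxolane-3,3-dicarboxylate (racemic, not isolated) | COc1cc([C@H]2O[C@@H](c3cc(OC)c(OCc4ccccc4)c(OC)c3)[C@@H](CO)C2(C(=O)OC)C(=O)OC)cc(OC)c1OCc5ccccc5 | intermediate
12 | methyl 6,8-bis[4-(benzyloxy)-3,5-dimethoxyphenyl]-2-oxo-3,7-dioxabicyclo[3.3.0]octane-1-carboxylate, cis-fused, both aryl groups cis to the lactone ring (racemic; C1 = oxolane C3, C5 = oxolane C4, C6 = oxolane C5, C8 = oxolane C2) | COc1cc([C@H]2O[C@@H](c3cc(OC)c(OCc4ccccc4)c(OC)c3)[C@H]5COC(=O)[C@@]25C(=O)OC)cc(OC)c1OCc6ccccc6 | intermediate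
13 | 6,8-bis[4-(benzyloxy)-3,5-dimethoxyphenyl]-3,7-dioxabicyclo[3.3.0]octan-2-one, cis-fused, both aryl groups cis to the lactone ring (racemic) | COc1cc([C@H]2O[C@@H](c3cc(OC)c(OCc4ccccc4)c(OC)c3)[C@H]5COC(=O)[C@@H]25)cc(OC)c1OCc6ccccc6 | intermediate
14 | all-cis-{2,5-bis[4-(benzyloxy)-3,5-dimethoxyphenyl]oxolane-3,4-diyl}dimethanol (meso) | COc1cc([C@H]2O[C@@H](c3cc(OC)c(OCc4ccccc4)c(OC)c3)[C@@H](CO)[C@H]2CO)cc(OC)c1OCc5ccccc5 | intermediate
15 | (2R,3R,4S,5S)-[2,5-bis(4-hydroxy-3,5-dimethoxyphenyl)oxolane-3,4-diyl]dimethanol (meso, all-cis) | COc1cc([C@H]2O[C@@H](c3cc(OC)c(O)c(OC)c3)[C@@H](CO)[C@H]2CO)cc(OC)c1O | target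

**Totals**
Total step count: 11.
Longest linear sequence: 10 steps (1, 2, 3, 4, 6, 7, 8, 9, 10, 11). Step 5 runs on a side branch, and 2 is used twice.

**Steps most likely to fail**

Step 7. The electron-rich benzylic centre may ionise fully before the aldehyde arrives, which would erase the inversion on which the 4,5-cis relationship rests. The opened ion pair may also lose a proton. Long contact with the Lewis acid may reopen the product and erode the 2,5-cis relationship.

The fallback sets out from 2 and comes back at 15. It gives up the annulation and sets all four stereocentres by adding hydrogen to one face of a flat furan, the classical entry to all-cis diaryloxolanes.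
- Roskamp homologation of 2 with ethyl diazoacetate (SnCl2 cat., CH2Cl2) gives ethyl 3-[4-(benzyloxy)-3,5-dimethoxyphenyl]-3-oxopropanoate F1.
- Oxidative enolate dimerisation (NaH, then I2, THF) gives diethyl 2,3-bis[4-(benzyloxy)-3,5-dimethoxybenzoyl]butanedioate F2.
- Paal–Knorr cyclodehydration (p-TsOH, toluene, reflux) gives diethyl 2,5-bis[4-(benzyloxy)-3,5-dimethoxyphenyl]furan-3,4-dicarboxylate F3.
- Hydrogenation over 10% Pd/C under pressure in EtOH saturates the furan from one face and removes both benzyl groups, giving diethyl all-cis-2,5-bis(4-hydroxy-3,5-dimethoxyphenyl)oxolane-3,4-dicarboxylate F4.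
- Excess LiAlH4 in THF reduces F4 to 15.

Step 6. The malonate carbene may add too slowly to the hindered 1,2-disubstituted alkene. Carbene dimerisation and attack on the electron-rich arenes or benzylic C–H bonds would then take over.

The fallback sets out from 5 and comes back at 9. It builds the three-membered ring by a Michael-initiated ring closure instead of a carbene transfer.
- MnO2 oxidation of 5 (CH2Cl2) gives (E)-3-[4-(benzyloxy)-3,5-dimethoxyphenyl]prop-2-enal F5.
- Iminium-catalysed conjugate addition of dimethyl bromomalonate, followed by intramolecular enamine alkylation, gives dimethyl trans-2-[4-(benzyloxy)-3,5-dimethoxyphenyl]-3-formylcyclopropane-1,1-dicarboxylate F6. The conditions are α,α-diphenylprolinol trimethylsilyl ether (20 mol%), 2,6-lutidine and CH2Cl2, and either antipode of the catalyst serves because the target is meso.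
- Brief NaBH4 reduction at 0 °C gives dimethyl trans-2-[4-(benzyloxy)-3,5-dimethoxyphenyl]-3-(hydroxymethyl)cyclopropane-1,1-dicarboxylate F7.
- F7 is silylated at once (TBDPSCl, imidazole) to give 9.

Step 9. At the temperature needed, the lactone enolate may expel O1 from C2 and reclose with loss of configuration, or the strained all-cis framework may epimerise at a benzylic carbon.

The fallback sets out from 12 and comes back at 13. It replaces the anionic decarboxylation by a radical one at room temperature.
- Saponification with LiOH in aqueous THF and acidification, which recloses the lactone, gives 6,8-bis[4-(benzyloxy)-3,5-dimethoxyphenyl]-2-oxo-3,7-dioxabicyclo[3.3.0]octane-1-carboxylic acid F8.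
- Coupling with 1-hydroxypyridine-2(1H)-thione (DCC, CH2Cl2, dark) gives the Barton ester 2-thioxopyridin-1(2H)-yl 6,8-bis[4-(benzyloxy)-3,5-dimethoxyphenyl]-2-oxo-3,7-dioxabicyclo[3.3.0]octane-1-carboxylate F9.
- Irradiation of F9 with visible light in the presence of t-BuSH (Barton reductive decarboxylation) causes loss of CO2.
- The ring-fusion radical can accept hydrogen only so as to restore the cis fusion, which gives 13.

**Further compounds**
F1 | step 7 | ethyl 3-[4-(benzyloxy)-3,5-dimethoxyphenyl]-3-oxopropanoate | CCOC(=O)CC(=O)c1cc(OC)c(OCc2ccccc2)c(OC)c1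
F2 | step 7 | diethyl 2,3-bis[4-(benzyloxy)-3,5-dimethoxybenzoyl]butanedioate (diastereomer mixture; both centres are erased in F3) | CCOC(=O)C(C(=O)c1cc(OC)c(OCc2ccccc2)c(OC)c1)C(C(=O)OCC)C(=O)c3cc(OC)c(OCc4ccccc4)c(OC)c3
F3 | step 7 | diethyl 2,5-bis[4-(benzyloxy)-3,5-dimethoxyphenyl]furan-3,4-dicarboxylate | CCOC(=O)c1c(C(=O)OCC)c(-c2cc(OC)c(OCc3ccccc3)c(OC)c2)oc1-c4cc(OC)c(OCc5ccccc5)c(OC)c4
F4 | step 7 | diethyl all-cis-2,5-bis(4-hydroxy-3,5-dimethoxyphenyl)oxolane-3,4-dicarboxylate (meso) | COc1cc([C@H]2O[C@@H](c3cc(OC)c(O)c(OC)c3)[C@@H](C(=O)OCC)[C@H]2C(=O)OCC)cc(OC)c1O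
F5 | step 6 | (E)-3-[4-(benzyloxy)-3,5-dimethoxyphenyl]prop-2-enal | O=C/C=C/c1cc(OC)c(OCc2ccccc2)c(OC)c1
F6 | step 6 | dimethyl trans-2-[4-(benzyloxy)-3,5-dimethoxyphenyl]-3-formylcyclopropane-1,1-dicarboxylate | COC(=O)C1(C(=O)OC)[C@H](c2cc(OC)c(OCc3ccccc3)c(OC)c2)[C@H]1C=O
F7 | step 6 | dimethyl trans-2-[4-(benzyloxy)-3,5-dimethoxyphenyl]-3-(hydroxymethyl)cyclopropane-1,1-dicarboxylate | COC(=O)C1(C(=O)OC)[C@H](c2cc(OC)c(OCc3ccccc3)c(OC)c2)[C@H]1CO
F8 | step 9 | 6,8-bis[4-(benzyloxy)-3,5-dimethoxyphenyl]-2-oxo-3,7-dioxabicyclo[3.3.0]octane-1-carboxylic acid (cis-fused, aryl groups cis to the lactone ring) | COc1cc([C@H]2O[C@@H](c3cc(OC)c(OCc4ccccc4)c(OC)c3)[C@H]5COC(=O)[C@@]25C(=O)O)cc(OC)c1OCc6ccccc6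
F9 | step 9 | 2-thioxopyridin-1(2H)-yl 6,8-bis[4-(benzyloxy)-3,5-dimethoxyphenyl]-2-oxo-3,7-dioxabicyclo[3.3.0]octane-1-carboxylate (Barton ester) | COc1cc([C@H]2O[C@@H](c3cc(OC)c(OCc4ccccc4)c(OC)c3)[C@H]5COC(=O)[C@@]25C(=O)ON7C=CC=CC7=S)cc(OC)c1OCc6ccccc6
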